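(The numbers are made up, and the outcome is calculated.)

The clock stops at 25 s, so I ask how long a unit of substrate needs to become target.

    substrate → intermediate A (k1 = 0.103 s⁻¹)
    substrate → intermediate B (k2 = 0.0739 s⁻¹)
    substrate + reagent ⇌ intermediate C (K3 = 8.2 L mol⁻¹, k3 = 0.216 L mol⁻¹ s⁻¹)
    reagent + intermediate A ⇌ intermediate D (K4 = 68.3 L mol⁻¹, k4 = 5.49 L mol⁻¹ s⁻¹)
    intermediate B → target (k5 = 0.343 s⁻¹)
    intermediate B ⇌ intermediate A (K6 = 0.19, k6 = 0.0679 s⁻¹)
    2 substrate → self-condensation product (k7 = 0.00142 L mol⁻¹ s⁻¹)

in all of them: time 25 s
- teal: substrate 20 mM; reagent 0.700 equiv (fed, over 15 s); all else is in the flask from the start; the feed brings no volume worth counting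
- violet: substrate 20 mM (fed, over 15 s); reagent 0.700 equiv; all else is in the flask from the start; the feed brings no volume worth counting
- grey: substrate 20 mM; reagent 0.700 equiv; everything together at the start

- a species is counted by the substrate in it: one self-condensation product counts as two
- where a step has two of a species, its rate is k times that concentration squared, and two are used at each turn
- run time (teal): 25 s

* which flask leads in amount of target, in percent of the substrate charged ("all alike" within 1.5 percentage points) (teal / violet / grey / all alike)
* how much target is there at the end, in percent of the substrate charged: teal
* how much target is there at the end, in percent of the substrate charged: violet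
* how much target is there at the end, in percent of the substrate charged: grey

I first sort the numbers by what an error in them costs. Each term below is time added to the wait, so a tenth off in a term moves the wait by a tenth of that term. Self-condensation can go, since its first half-life of 4.89 h is far longer than the run. A unit spends 5.65 s on average as substrate, and this is the term I must know best. It then spends 2.92 s as intermediate B and, counting its returns through step 6, 2.18 s as free intermediate A.

I hold reagent at its charge, which makes steps 3 and 4 pseudo-first-order. At balance in step 4, intermediate D stands to free intermediate A as its equilibrium constant times reagent, 0.956, which I call the holding number. A unit that enters intermediate D also leaves it, so with reagent held the same ratio holds for time summed over a unit's whole life, even where the step lags at a given moment, and the rate constant of step 4 drops out of the wait. So intermediate D adds 2.09 s, while intermediate C adds 0.649 s, which is less.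

The average wait is 13.5 s, which leaves grey a margin of 11.5 s. Violet's substrate enters on average at 7.50 s, so its margin is 4.01 s. If teal's reagent counts as half its charge, its wait falls to 12.1 s. I commit to teal ahead of grey, with violet behind both.

The forecast says teal, with 91.5% for teal, 72% for violet and 89.5% for grey, and for violet it names “the late substrate feed that leaves too little time to finish”. Its order is mine.

The flasks give 91.5% in teal, 75.4% in violet and 88.9% in grey, so teal leads. At the end, grey has 4.27% as intermediate D beside 1.97% as free intermediate A, a ratio of 2.17, above the holding number of 0.956. A further flask like teal, with 50 mM of substrate, has a holding number of 2.39 at full charge, and the same reckoning lengthens its wait to 14.2 s. That flask ends with 87.4% as target and 6.48% as intermediate D.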